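**Retrosynthetic overview**
1. Target 22 ← enantioselective CBS reduction of the C3' ketone 20 (sets the only stereocentre).
2. 20 ← both rings closed in one pot: double 6π-electrocyclisation of an acyclic C40 bis(dienylallene) 18, made in situ by two SN2' cuprate substitutions on the bis(propargylic acetate) 11.
3. Ring A comes from a (Z)-dienyl cuprate (isobutenyl cuprate + acetylene); ring B from a 2-ethoxydienyl cuprate (isobutenyl cuprate + ethoxyethyne), its enol ether becoming the enone.
4. 11 ← prop-1-ynyl Grignard addition/acetylation of the retro-C22 dialdehyde 8.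
5. 8 ← two rounds of two-directional HWE/DIBAL from glyoxal and a C5 cyanophosphonate.

Assumption: E/Z isomers at the trisubstituted chain double bonds (commercial 2 is an E/Z mixture) and at the labile exocyclic 6,7/6',7' bonds are equilibrated with cat. I2 and the isomer drawn is isolated by crystallisation or chromatography; glyoxal is used as its trimer dihydrate.

Carotenoid numbering is used for the C40 compounds (ring atoms C1–C6, chain C7–C15 and C15'–C7', primed ring = ring B).

**Step 1**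
Reactants: 1 glyoxal; 2 diethyl [(2E)-3-cyano-2-methylprop-2-en-1-yl]phosphonate
Product: 3 (2E,4E,6E,8E)-3,8-dimethyldeca-2,4,6,8-tetraenedinitrile
Conditions: 2 (2.6 eq), NaH, THF, 0 °C; glyoxal trimer dihydrate, 0 °C → rt; recryst.
Reagents that add atoms: none
Why: Two-directional Horner–Wadsworth–Emmons olefination of both glyoxal carbonyls by the vinylogous cyanophosphonate anion gives the two new E-disubstituted double bonds, as in retinonitrile chain extensions; no stereocentre is formed.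

**Step 2**
Reactants: 3 (2E,4E,6E,8E)-3,8-dimethyldeca-2,4,6,8-tetraenedinitrile
Product: 5 (2E,4E,6E,8E)-3,8-dimethyldeca-2,4,6,8-tetraenedial, via bis(N-diisobutylaluminio)diimine 4 (not isolated)
Conditions: DIBAL-H (2.5 eq), CH2Cl2, −78 → −40 °C; 1 M HCl, 0 °C
Reagents that add atoms: water, O
Why: DIBAL-H adds once to each conjugated nitrile (1,2-hydroalumination) and the N-aluminoimine is hydrolysed to the enal on work-up, the standard nitrile-to-aldehyde reduction used for retinonitrile; no stereocentre is formed.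

**Step 3**
Reactants: 5 (2E,4E,6E,8E)-3,8-dimethyldeca-2,4,6,8-tetraenedial; 2 diethyl [(2E)-3-cyano-2-methylprop-2-en-1-yl]phosphonate
Product: 6 (2E,4E,6E,8E,10E,12E,14E,16E)-3,7,12,16-tetramethyloctadeca-2,4,6,8,10,12,14,16-octaenedinitrile
Conditions: 2 (2.4 eq), NaH, THF, 0 °C → rt; recryst.
Reagents that add atoms: none
Why: A second two-directional Horner–Wadsworth–Emmons olefination at both enal termini extends the chain by C5 at each end with E-selective formation of the new disubstituted double bonds; no stereocentre is formed.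

**Step 4**
Reactants: 6 (2E,4E,6E,8E,10E,12E,14E,16E)-3,7,12,16-tetramethyloctadeca-2,4,6,8,10,12,14,16-octaenedinitrile
Product: 8 (2E,4E,6E,8E,10E,12E,14E,16E)-3,7,12,16-tetramethyloctadeca-2,4,6,8,10,12,14,16-octaenedial, via bis(N-diisobutylaluminio)diimine 7 (not isolated)
Conditions: DIBAL-H (2.5 eq), CH2Cl2/toluene, −78 → −40 °C; 1 M HCl, 0 °C
Reagents that add atoms: water, O
Why: Same DIBAL-H nitrile-to-aldehyde reduction as in step 2; it gives the retro-patterned C22 dialdehyde whose CHO carbons become C7 and C7'; no stereocentre is formed.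

**Step 5**
Reactants: 8 (2E,4E,6E,8E,10E,12E,14E,16E)-3,7,12,16-tetramethyloctadeca-2,4,6,8,10,12,14,16-octaenedial; 9 prop-1-yn-1-ylmagnesium bromide
Product: 11 (5E,7E,9E,11E,13E,15E,17E,19E)-6,10,15,19-tetramethyltetracosa-5,7,9,11,13,15,17,19-octaene-2,22-diyne-4,21-diyl diacetate, via bis(bromomagnesium alkoxide) 10 (not isolated)
Conditions: 9 (2.5 eq), THF, −40 → 0 °C; Ac2O (4 eq), DMAP (cat.), 0 °C; NaHCO3 work-up, Et3N-deactivated SiO2
Reagents that add atoms: acetic anhydride, CC(=O)OC(C)=O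
Why: Alkynyl Grignard reagents add strictly 1,2 to polyenals and the magnesium alkoxide is acetylated in situ; the two carbinol centres form unselectively (rac/meso mixture) and are destroyed in step 6.

**Step 6**
Reactants: 11 (5E,7E,9E,11E,13E,15E,17E,19E)-6,10,15,19-tetramethyltetracosa-5,7,9,11,13,15,17,19-octaene-2,22-diyne-4,21-diyl diacetate; 12 1-bromo-2-methylprop-1-ene; 13 acetylene; 14 ethoxyethyne
Product: 20 2,3,4',5'-tetradehydro-4,5'-retro-β,β-caroten-3'-one, via 2-methylprop-1-enyllithium 15 (not isolated), via Z-dienyl cuprate 16 (not isolated), via ethoxydienyl cuprate 17 (not isolated), via acyclic bis(dienylallene) 18 (not isolated), via bicyclic ethyl dienol ether 19 (not isolated)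
Conditions: 12, Li, Et2O, 0 °C; CuBr·SMe2 (0.5 eq per Li reagent), −40 °C; one half + HC≡CH, −50 → −10 °C; other half + 14, THF, −60 → −40 °C; combine at −78 °C (1.3 eq each), add 11, −78 → −30 °C; then rt, 12 h, dark; aq. NH4Cl; oxalic acid, THF–H2O, 0 °C; cat. I2, hν; SiO2
Reagents that add atoms: water, O
Why: Proposed new method: syn-carbocupration (Normant type) of acetylene and of ethoxyethyne by the isobutenyl cuprate gives the two (Z)-configured dienyl cuprates 16 and 17, anti-SN2' displacement of each propargylic acetate (the known cuprate route to vinylallenes) places them on C5 and C5' to give bis(dienylallene) 18, whose two cis-hexatriene units (C1=C2–C3=C4–C5=C6 with an unhindered sp terminus) close by thermal disrotatory 6π-electrocyclisation at rt (closest known reaction: room-temperature dienylallene to alkylidenecyclohexadiene closure) to form both rings and both exocyclic 6,7-alkenes in one pot, after which the ring-B enol ether is hydrolysed to the enone; the two termini react independently, so the mixed product is statistical (at most 50 %, separated from the bis-hydrocarbon and the diketone), and no stereocentre is formed.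

**Step 7**
Reactants: 20 2,3,4',5'-tetradehydro-4,5'-retro-β,β-caroten-3'-one
Product: 22 (3'S)-2,3,4',5'-tetradehydro-4,5'-retro-β,β-caroten-3'-ol, via catecholborate ester 21 (not isolated)
Conditions: (R)-2-methyl-CBS-oxazaborolidine (0.5 eq), catecholborane (1.8 eq), toluene/CH2Cl2, −78 → −40 °C; MeOH, then aq. NaOH wash; recryst. in the dark
Reagents that add atoms: none
Why: Corey–Bakshi–Shibata reduction gives clean 1,2-reduction of the enone, and with the C4'=C5' alkenyl arm as the large group and C2'H2 as the small group the (R)-catalyst delivers hydride to the face that gives the (3'S)-allylic alcohol.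

**Compound list**
1 | glyoxal (ethanedial, used as trimer dihydrate) | O=CC=O | starting material
2 | diethyl [(2E)-3-cyano-2-methylprop-2-en-1-yl]phosphonate | CCOP(=O)(OCC)C/C(C)=C/C#N | starting material
3 | (2E,4E,6E,8E)-3,8-dimethyldeca-2,4,6,8-tetraenedinitrile | N#C/C=C(C)/C=C/C=C/C(C)=C/C#N | intermediate
4 | N,N'-bis(diisobutylalumanyl)-(2E,4E,6E,8E)-3,8-dimethyldeca-2,4,6,8-tetraene-1,10-diimine (in situ) | CC(C)C[Al](CC(C)C)N=C/C=C(C)/C=C/C=C/C(C)=C/C=N[Al](CC(C)C)CC(C)C | intermediate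
5 | (2E,4E,6E,8E)-3,8-dimethyldeca-2,4,6,8-tetraenedial | O=C/C=C(C)/C=C/C=C/C(C)=C/C=O | intermediate
6 | (2E,4E,6E,8E,10E,12E,14E,16E)-3,7,12,16-tetramethyloctadeca-2,4,6,8,10,12,14,16-octaenedinitrile | N#C/C=C(C)/C=C/C=C(C)/C=C/C=C/C(C)=C/C=C/C(C)=C/C#N | intermediate
7 | N,N'-bis(diisobutylalumanyl) diimine of the all-E C22 dialdehyde 8 (in situ) | CC(C)C[Al](CC(C)C)N=C/C=C(C)/C=C/C=C(C)/C=C/C=C/C(C)=C/C=C/C(C)=C/C=N[Al](CC(C)C)CC(C)C | intermediate
8 | (2E,4E,6E,8E,10E,12E,14E,16E)-3,7,12,16-tetramethyloctadeca-2,4,6,8,10,12,14,16-octaenedial | O=C/C=C(C)/C=C/C=C(C)/C=C/C=C/C(C)=C/C=C/C(C)=C/C=O | intermediate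
9 | prop-1-yn-1-ylmagnesium bromide | CC#C[Mg]Br | starting material
10 | bis(bromomagnesium) 4,21-dialkoxide of the all-E 6,10,15,19-tetramethyltetracosa-5,7,9,11,13,15,17,19-octaene-2,22-diyne-4,21-diol (in situ, rac/meso) | CC#CC(O[Mg]Br)/C=C(C)/C=C/C=C(C)/C=C/C=C/C(C)=C/C=C/C(C)=C/C(O[Mg]Br)C#CC | intermediate
11 | (5E,7E,9E,11E,13E,15E,17E,19E)-6,10,15,19-tetramethyltetracosa-5,7,9,11,13,15,17,19-octaene-2,22-diyne-4,21-diyl diacetate (rac/meso at C4 and C21) | CC#CC(OC(C)=O)/C=C(C)/C=C/C=C(C)/C=C/C=C/C(C)=C/C=C/C(C)=C/C(OC(C)=O)C#CC | intermediate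
12 | 1-bromo-2-methylprop-1-ene | CC(C)=CBr | starting material
13 | acetylene | C#C | starting material
14 | ethoxyethyne | CCOC#C | starting material
15 | 2-methylprop-1-enyllithium (in situ) | [Li]C=C(C)C | intermediate
16 | lithium bis[(1Z)-4-methylpenta-1,3-dien-1-yl]cuprate (in situ) | [Li+].CC(C)=C/C=C\[Cu-]/C=C\C=C(C)C | intermediate
17 | lithium bis[(1E)-2-ethoxy-4-methylpenta-1,3-dien-1-yl]cuprate (in situ; Cu cis to the isobutenyl group) | [Li+].CC(C)=C/C(OCC)=C\[Cu-]/C=C(OCC)\C=C(C)C | intermediate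
18 | acyclic C40 bis(dienylallene) (in situ): Me2C=CH–CH=CH(Z)–C(Me)=C=CH–[all-E C8–C8' octaene of 11]–CH=C=C(Me)–CH=C(OEt)–CH=CMe2, with C2' cis to C5' across C3'=C4'; allene axes unspecified | CC(C)=C/C=C\C(C)=C=C/C=C(C)/C=C/C=C(C)/C=C/C=C/C(C)=C/C=C/C(C)=C/C=C=C(C)/C=C(OCC)\C=C(C)C | intermediate
19 | 3'-ethoxy-2,3,2',3',4',5'-hexadehydro-4,5'-retro-β,β-carotene (in situ; ring A = 2,6,6-trimethylcyclohexa-2,4-dien-1-ylidene, ring B = 4-ethoxy-2,6,6-trimethylcyclohexa-2,4-dien-1-ylidene; 6,7 and 6',7' E/Z mixture, chain all-E) | CC1=CC=CC(C)(C)C1=C/C=C(C)/C=C/C=C(C)/C=C/C=C/C(C)=C/C=C/C(C)=C/C=C1C(C)=CC(OCC)=CC1(C)C | intermediate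
20 | 2,3,4',5'-tetradehydro-4,5'-retro-β,β-caroten-3'-one (ring A as in the target, ring B = 2,6,6-trimethyl-4-oxocyclohex-2-en-1-ylidene; chain all-E; C8 and C8' on the gem-dimethyl side of the exocyclic double bonds) | CC1=CC=CC(C)(C)\C1=C/C=C(C)/C=C/C=C(C)/C=C/C=C/C(C)=C/C=C/C(C)=C/C=C1/C(C)=CC(=O)CC1(C)C | intermediate
21 | 2-alkoxy-1,3,2-benzodioxaborole (catecholborate) of 22 at O3' (in situ, 3'S) | CC1=CC=CC(C)(C)\C1=C/C=C(C)/C=C/C=C(C)/C=C/C=C/C(C)=C/C=C/C(C)=C/C=C1/C(C)=C[C@@H](OB2Oc3ccccc3O2)CC1(C)C | intermediate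
22 | (3'S)-2,3,4',5'-tetradehydro-4,5'-retro-β,β-caroten-3'-ol (anhydroeschscholtzxanthin, CNP0202479.1) | CC1=CC=CC(C)(C)\C1=C/C=C(C)/C=C/C=C(C)/C=C/C=C/C(C)=C/C=C/C(C)=C/C=C1/C(C)=C[C@@H](O)CC1(C)C | target

**Total step count:** 7. **Longest linear sequence:** 7 (fully linear; 1, 2, 9, 12, 13 and 14 are commercial).

**Steps most likely to fail**

Step 6 (one-pot cuprate/double electrocyclisation). Risks: sluggish alkenyl transfer in the carbocupration, β-elimination of the ethoxyvinyl cuprate above about −20 °C, [1,5]/[1,7]-H shifts of the vinylallene competing with ring closure, and the 50 % statistical ceiling.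

Step 7 (CBS reduction). Risks: the neopentyl-type C2' methylene may erode facial discrimination, and the polyene-conjugated ketone is a weak electrophile. The fallback sets out from ketone 20 and re-joins at 22. Luche reduction (NaBH4, CeCl3, MeOH/THF) gives the racemic alcohol F1. Acylation with (1S)-camphanoyl chloride/pyridine gives the diastereomeric esters, the (3'S)-camphanate F2 and the (3'R)-camphanate F3, which are separated by HPLC or crystallisation. Methanolysis of F2 (K2CO3, MeOH) gives 22.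

Step 1 (double HWE on glyoxal). Risks: glyoxal oligomerises or undergoes Cannizzaro-type reaction under base, and its hydrate water quenches the anion. The fallback sets out from phosphonate 2 and re-joins at dinitrile 3. HWE of 2 with 2,2-dimethoxyacetaldehyde gives (2E,4E)-6,6-dimethoxy-3-methylhexa-2,4-dienenitrile F4. Aqueous acid unmasks (2E,4E)-3-methyl-6-oxohexa-2,4-dienenitrile F5. A second HWE of F5 with 2 gives 3.

**Further compounds**
F1 | step 7 | racemic 2,3,4',5'-tetradehydro-4,5'-retro-β,β-caroten-3'-ol | CC1=CC=CC(C)(C)\C1=C/C=C(C)/C=C/C=C(C)/C=C/C=C/C(C)=C/C=C/C(C)=C/C=C1/C(C)=CC(O)CC1(C)C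
F2 | step 7 | (3'S)-alcohol (1S)-camphanate | CC1=CC=CC(C)(C)\C1=C/C=C(C)/C=C/C=C(C)/C=C/C=C/C(C)=C/C=C/C(C)=C/C=C1/C(C)=C[C@@H](OC(=O)[C@@]23CC[C@@](C)(C(=O)O2)C3(C)C)CC1(C)C
F3 | step 7 | (3'R)-alcohol (1S)-camphanate | CC1=CC=CC(C)(C)\C1=C/C=C(C)/C=C/C=C(C)/C=C/C=C/C(C)=C/C=C/C(C)=C/C=C1/C(C)=C[C@H](OC(=O)[C@@]23CC[C@@](C)(C(=O)O2)C3(C)C)CC1(C)C
F4 | step 1 | (2E,4E)-6,6-dimethoxy-3-methylhexa-2,4-dienenitrile | COC(OC)/C=C/C(C)=C/C#N
F5 | step 1 | (2E,4E)-3-methyl-6-oxohexa-2,4-dienenitrile | O=C/C=C/C(C)=C/C#N
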